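My unit was the percent of the X charged, because the tables read in it, and one percent of J costs more Z in a flask with much X than in a flask with little.

| flask | X | Z | remark | time |
|---|---|---|---|---|
| eta | 0.20 M (in portions, 3) | 0.36 M | run made earlier; portions every 12 s |  |
| beta | 0.80 M (in portions, 3) | 0.36 M | run made earlier; portions every 12 s |  |
| zeta | 0.40 M (in portions, 3) | 0.54 M | run made earlier; portions every 12 s |  |
| flask | 0.40 M (in portions, 3) | 0.360 M | the portions of X follow each other after 12 s, the first at the start | 30 min |

| run | time / min | X / % | J / % | Q / % |
|---|---|---|---|---|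
| eta | 5.00 | 4.2 | 91.9 | 4.7 |
| eta | 12.0 | 0 | 99.2 | 0 |
| eta | 25.0 | 0 | 101.0 | 1.2 |
| eta | 40.0 | 0 | 99.9 | 1.8 |
| beta | 5.00 | 2.1 | 43.6 | 0.3 |
| beta | 12.0 | 0.4 | 45.5 | 0.9 |
| beta | 25.0 | 0 | 46.6 | 0 |
| beta | 40.0 | 0 | 44.0 | 0.2 |
| zeta | 10.0 | 1.9 | 101.2 | 1.5 |
| zeta | 20.0 | 0.9 | 100.6 | 0 |
| zeta | 25.0 | 0 | 99.4 | 0 |
| zeta | 40.0 | 0.7 | 99.6 | 0.5 |

(scatter of a reading: 1 percentage point)

- the numbers in the tables scatter with a standard deviation of 1 percentage point
- the reaction counts as stopped when no species that holds the X changes by six tenths of a point or more over the second half of the time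

* why nothing more happens at 30 min, or that something still does (it is still moving / all of X has reacted)
* conversion of X at 30 min
* amount of J at 30 min, in percent of the X charged

I built the flask one process at a time. First I took the main step by itself, X and Z giving J mole for mole. The runs supported this: eta and zeta, with Z above X, read J at 99.9% and 99.6% at 40.0 min, while beta, with [Z]/[X] at 45.0%, read J between 43.6% and 46.6%. In the flask, Z at 0.360 M stood below X at 0.40 M, which makes Z the limiting reagent, so from the main step I reckoned J at 90.0%. This is the ceiling, the smaller of [Z]/[X] as charged and 100 percent, which is the most J that one Z per J allows, in percent of the X charged.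

Next I added a route for the X beyond what Z could take: in beta, X read 2.1% at 5.00 min and 0% at 25.0 min, while J stayed level within the scatter. In the flask this route had a surplus of 0.0400 M of X to take, so it raised the conversion I expected but left the ceiling where it was.

Last came the rest. Q read 4.7% in eta at 5.00 min and 0% at 12.0 min, so I treated it as passing. The portions in the flask ended after 24.0 s, far shorter than 30 min. Neither changed my number.

The forecast agreed: all of X has reacted, conversion 100%, J 90%, on the ground that “J tracks whichever of X or Z is scarcer”.

The flask gave this: all of X has reacted, conversion 100%, J 90.0%.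

    X → L (k = 0.0130 s⁻¹)
    Z + L → Q (k = 0.150 L mol⁻¹ s⁻¹)
    Q → J (k = 0.0280 s⁻¹)

In this scheme each J takes one Z on its way through L and Q; the flask stood at the ceiling of 90.0%, with the surplus as L, 10.0% of the X charged at 30.0 min. The depletion of Z, with 0% of it left, is the reason: the same run without that depletion gives J 100%, not 90.0%. A neighbouring flask with 1.6 M of X has a ceiling of 22.5%, and it gave J 22.5%.

(Readings and results are calculated on assumed constants; scatter was added.)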